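**Retrosynthetic overview**
- Pakyonol 20 comes from macrocyclic stilbene 19 by one hydrogenation that saturates the alkene and removes the benzyl ether. The 20-membered ring is the only ring built; it is closed late by an intramolecular Wittig reaction between a ring B benzylphosphonium and a ring C aldehyde (17).
- 17 comes from bibenzyl phenol 9 by SNAr of the ring D phenol on 3-benzyloxy-4-fluorobenzaldehyde 11 (ring C–O–ring D ether), then acetal protection, LiAlH4 reduction and PPh3·HBr.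
- 9 carries the ring A–CH2CH2–ring D bridge, made in the key step: an intermolecular Perkin-type aldol condensation of aldehyde 3 (fragment A–O–B) with 3-hydroxyphenylacetic acid 4 (fragment D), followed by decarboxylation, deacetylation and hydrogenation.
- 3 comes from isovanillin 1 and methyl 4-fluorobenzoate 2 by SNAr (ring A–O–ring B ether).

Assumption: the target SMILES has no stereocentre and no configurationally stable axis, so the compound is achiral and no asymmetric step is needed.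

**Route**

Step 1
Reactants: 1 isovanillin (3-hydroxy-4-methoxybenzaldehyde); 2 methyl 4-fluorobenzoate
Product: 3 methyl 4-(5-formyl-2-methoxyphenoxy)benzoate
Conditions: K2CO3, dry DMSO, 120 °C
Reagents that add atoms: none
Why: Nucleophilic aromatic substitution (SNAr) of the para-ester-activated fluoride by the isovanillin phenoxide gives the ring A–O–ring B diaryl ether, with no enolisable position to interfere.

Step 2
Reactants: 3 methyl 4-(5-formyl-2-methoxyphenoxy)benzoate; 4 3-hydroxyphenylacetic acid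
Product: 6 (E)-2-(3-acetoxyphenyl)-3-{4-methoxy-3-[4-(methoxycarbonyl)phenoxy]phenyl}prop-2-enoic acid, via mixed anhydride 5 (not isolated)
Conditions: Ac2O, Et3N, 120 °C; then H2O, aq. HCl
Reagents that add atoms: acetic anhydride, CC(=O)OC(C)=O
Why: Perkin (Oglialoro) condensation: the enolate of the arylacetic mixed anhydride adds to the aldehyde in an intermolecular aldol reaction, and acyl transfer with loss of acetate gives the E acid (aryl groups cis) while the phenol is masked as its acetate.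

Step 3
Reactants: 6 (E)-2-(3-acetoxyphenyl)-3-{4-methoxy-3-[4-(methoxycarbonyl)phenoxy]phenyl}prop-2-enoic acid
Product: 7 methyl 4-{5-[(Z)-2-(3-acetoxyphenyl)ethenyl]-2-methoxyphenoxy}benzoate
Conditions: Cu powder (0.2 equiv), quinoline, 220 °C, N2
Reagents that add atoms: none
Why: Copper-mediated protodecarboxylation of the α-arylcinnamic acid proceeds with retention to the Z stilbene; the geometry does not matter because the alkene is hydrogenated in step 5.

Step 4
Reactants: 7 methyl 4-{5-[(Z)-2-(3-acetoxyphenyl)ethenyl]-2-methoxyphenoxy}benzoate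
Product: 8 methyl 4-{5-[(Z)-2-(3-hydroxyphenyl)ethenyl]-2-methoxyphenoxy}benzoate
Conditions: K2CO3 (0.2 equiv), MeOH/THF, rt
Reagents that add atoms: none
Why: Base-catalysed methanolysis (transesterification) removes the labile aryl acetate, while exchange at the methyl benzoate in methanol is degenerate.

Step 5
Reactants: 8 methyl 4-{5-[(Z)-2-(3-hydroxyphenyl)ethenyl]-2-methoxyphenoxy}benzoate
Product: 9 methyl 4-{5-[2-(3-hydroxyphenyl)ethyl]-2-methoxyphenoxy}benzoate
Conditions: H2 (1 atm), 10% Pd/C, EtOAc, rt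
Reagents that add atoms: none
Why: Catalytic hydrogenation saturates the stilbene to the bibenzyl without touching the ester, the phenol or the diaryl ether.

Step 6
Reactants: 10 4-fluoro-3-hydroxybenzaldehyde
Product: 11 3-(benzyloxy)-4-fluorobenzaldehyde
Conditions: BnBr, K2CO3, DMF, rt
Reagents that add atoms: benzyl bromide, BrCc1ccccc1
Why: Williamson ether synthesis protects the future free hydroxyl of ring C as a benzyl ether that is removed by the final hydrogenation.

Step 7
Reactants: 9 methyl 4-{5-[2-(3-hydroxyphenyl)ethyl]-2-methoxyphenoxy}benzoate; 11 3-(benzyloxy)-4-fluorobenzaldehyde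
Product: 12 methyl 4-[5-(2-{3-[2-(benzyloxy)-4-formylphenoxy]phenyl}ethyl)-2-methoxyphenoxy]benzoate
Conditions: K2CO3, dry DMAc, 140 °C
Reagents that add atoms: none
Why: SNAr of the ring D phenoxide on the fluoride para to the formyl group forms the ring C–O–ring D ether and installs the ring C aldehyde directly.

Step 8
Reactants: 12 methyl 4-[5-(2-{3-[2-(benzyloxy)-4-formylphenoxy]phenyl}ethyl)-2-methoxyphenoxy]benzoate
Product: 13 methyl 4-[5-(2-{3-[2-(benzyloxy)-4-(1,3-dioxolan-2-yl)phenoxy]phenyl}ethyl)-2-methoxyphenoxy]benzoate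
Conditions: ethylene glycol, p-TsOH (cat.), toluene, reflux, Dean–Stark
Reagents that add atoms: ethylene glycol, OCCO
Why: Acid-catalysed acetalisation with azeotropic water removal protects the aldehyde so that only the ester is reduced in the next step.

Step 9
Reactants: 13 methyl 4-[5-(2-{3-[2-(benzyloxy)-4-(1,3-dioxolan-2-yl)phenoxy]phenyl}ethyl)-2-methoxyphenoxy]benzoate
Product: 14 {4-[5-(2-{3-[2-(benzyloxy)-4-(1,3-dioxolan-2-yl)phenoxy]phenyl}ethyl)-2-methoxyphenoxy]phenyl}methanol
Conditions: LiAlH4, THF, 0 °C to rt; then H2O, 15% aq. NaOH, H2O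
Reagents that add atoms: none
Why: Hydride reduction of the benzoate gives the benzylic alcohol, and the basic work-up keeps the dioxolane intact.

Step 10
Reactants: 14 {4-[5-(2-{3-[2-(benzyloxy)-4-(1,3-dioxolan-2-yl)phenoxy]phenyl}ethyl)-2-methoxyphenoxy]phenyl}methanol
Product: 17 {4-[5-(2-{3-[2-(benzyloxy)-4-formylphenoxy]phenyl}ethyl)-2-methoxyphenoxy]benzyl}triphenylphosphonium bromide, via benzylic bromide 15 (not isolated), via acetal phosphonium bromide 16 (not isolated)
Conditions: PPh3·HBr, MeCN, reflux; then 1 M aq. HCl, THF, rt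
Reagents that add atoms: triphenylphosphine hydrobromide, [Br-].c1ccc(cc1)[PH+](c1ccccc1)c1ccccc1
Why: The para-aryloxybenzyl alcohol is converted by HBr into the bromide, which alkylates PPh3 (phosphonium salt formation), and the water released together with the acid hydrolyses the dioxolane to the aldehyde.

Step 11
Reactants: 17 {4-[5-(2-{3-[2-(benzyloxy)-4-formylphenoxy]phenyl}ethyl)-2-methoxyphenoxy]benzyl}triphenylphosphonium bromide
Product: 19 O-benzyl-didehydropakyonol (20-membered cyclic stilbene; Z/E mixture), via phosphonium ylide 18 (not isolated)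
Conditions: NaOMe (5 equiv), CH2Cl2, rt, 17 added over 24 h by syringe pump (final ca. 1 mM)
Reagents that add atoms: none
Why: Intramolecular Wittig olefination of the semi-stabilised benzylide with the ring C aldehyde under high dilution closes the macrocycle; the alkene geometry is removed in step 12.

Step 12
Reactants: 19 O-benzyl-didehydropakyonol (Z/E mixture)
Product: 20 pakyonol
Conditions: H2 (1 atm), 10% Pd/C, EtOAc/MeOH, rt
Reagents that add atoms: none
Why: One catalytic hydrogenation saturates the stilbene and cleaves the benzyl ether by hydrogenolysis, leaving the methyl ether and both diaryl ethers untouched.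

**Compound list**
1 | isovanillin (3-hydroxy-4-methoxybenzaldehyde) | COc1ccc(C=O)cc1O | starting material
2 | methyl 4-fluorobenzoate | COC(=O)c1ccc(F)cc1 | starting material
3 | methyl 4-(5-formyl-2-methoxyphenoxy)benzoate | COC(=O)c1ccc(Oc2cc(C=O)ccc2OC)cc1 | intermediate
4 | 3-hydroxyphenylacetic acid | OC(=O)Cc1cccc(O)c1 | starting material
5 | acetic 2-(3-acetoxyphenyl)acetic anhydride (mixed anhydride) | CC(=O)Oc1cccc(CC(=O)OC(C)=O)c1 | intermediate (not isolated)
6 | (E)-2-(3-acetoxyphenyl)-3-{4-methoxy-3-[4-(methoxycarbonyl)phenoxy]phenyl}prop-2-enoic acid | COC(=O)c1ccc(Oc2cc(/C=C(/C(=O)O)c3cccc(OC(C)=O)c3)ccc2OC)cc1 | intermediate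
7 | methyl 4-{5-[(Z)-2-(3-acetoxyphenyl)ethenyl]-2-methoxyphenoxy}benzoate | COC(=O)c1ccc(Oc2cc(/C=C\c3cccc(OC(C)=O)c3)ccc2OC)cc1 | intermediate
8 | methyl 4-{5-[(Z)-2-(3-hydroxyphenyl)ethenyl]-2-methoxyphenoxy}benzoate | COC(=O)c1ccc(Oc2cc(/C=C\c3cccc(O)c3)ccc2OC)cc1 | intermediate
9 | methyl 4-{5-[2-(3-hydroxyphenyl)ethyl]-2-methoxyphenoxy}benzoate | COC(=O)c1ccc(Oc2cc(CCc3cccc(O)c3)ccc2OC)cc1 | intermediate
10 | 4-fluoro-3-hydroxybenzaldehyde | O=Cc1ccc(F)c(O)c1 | starting material
11 | 3-(benzyloxy)-4-fluorobenzaldehyde | O=Cc1ccc(F)c(OCc2ccccc2)c1 | intermediate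
12 | methyl 4-[5-(2-{3-[2-(benzyloxy)-4-formylphenoxy]phenyl}ethyl)-2-methoxyphenoxy]benzoate | COC(=O)c1ccc(Oc2cc(CCc3cccc(Oc4ccc(C=O)cc4OCc4ccccc4)c3)ccc2OC)cc1 | intermediate
13 | methyl 4-[5-(2-{3-[2-(benzyloxy)-4-(1,3-dioxolan-2-yl)phenoxy]phenyl}ethyl)-2-methoxyphenoxy]benzoate | COC(=O)c1ccc(Oc2cc(CCc3cccc(Oc4ccc(C5OCCO5)cc4OCc4ccccc4)c3)ccc2OC)cc1 | intermediate
14 | {4-[5-(2-{3-[2-(benzyloxy)-4-(1,3-dioxolan-2-yl)phenoxy]phenyl}ethyl)-2-methoxyphenoxy]phenyl}methanol | OCc1ccc(Oc2cc(CCc3cccc(Oc4ccc(C5OCCO5)cc4OCc4ccccc4)c3)ccc2OC)cc1 | intermediate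
15 | 2-{3-(benzyloxy)-4-[3-(2-{3-[4-(bromomethyl)phenoxy]-4-methoxyphenyl}ethyl)phenoxy]phenyl}-1,3-dioxolane (benzylic bromide) | BrCc1ccc(Oc2cc(CCc3cccc(Oc4ccc(C5OCCO5)cc4OCc4ccccc4)c3)ccc2OC)cc1 | intermediate (not isolated)
16 | {4-[5-(2-{3-[2-(benzyloxy)-4-(1,3-dioxolan-2-yl)phenoxy]phenyl}ethyl)-2-methoxyphenoxy]benzyl}triphenylphosphonium bromide | [Br-].c1ccccc1[P+](c1ccccc1)(c1ccccc1)Cc1ccc(Oc2cc(CCc3cccc(Oc4ccc(C5OCCO5)cc4OCc4ccccc4)c3)ccc2OC)cc1 | intermediate (not isolated)
17 | {4-[5-(2-{3-[2-(benzyloxy)-4-formylphenoxy]phenyl}ethyl)-2-methoxyphenoxy]benzyl}triphenylphosphonium bromide | [Br-].c1ccccc1[P+](c1ccccc1)(c1ccccc1)Cc1ccc(Oc2cc(CCc3cccc(Oc4ccc(C=O)cc4OCc4ccccc4)c3)ccc2OC)cc1 | intermediate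
18 | phosphonium ylide of 17 | c1ccccc1P(c1ccccc1)(c1ccccc1)=Cc1ccc(Oc2cc(CCc3cccc(Oc4ccc(C=O)cc4OCc4ccccc4)c3)ccc2OC)cc1 | intermediate (not isolated)
19 | O-benzyl-didehydropakyonol: pakyonol benzyl ether with CH=CH in place of the CH2CH2 between rings B and C; Z/E mixture, so the double-bond geometry is left unspecified | COc1ccc2cc1Oc1ccc(cc1)C=Cc1ccc(c(OCc3ccccc3)c1)Oc1cccc(c1)CC2 | intermediate
20 | pakyonol (achiral) | COc1ccc2cc1Oc1ccc(cc1)CCc1ccc(c(O)c1)Oc1cccc(c1)CC2 | target

**Step count**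
Total: 12 steps. Longest linear sequence: 11 steps (steps 1–5 and 7–12, from isovanillin); step 6 is a one-step side branch.

**Steps most likely to fail, with fallbacks**

Risk at step 3 (decarboxylation at 220 °C; the methyl ester and the acetate may suffer, and the stilbene may degrade). The fallback sets out from 6 and avoids the thermal step. Hydrogenation of 6 (H2, 10% Pd/C, EtOAc/AcOH) gives racemic 2-(3-acetoxyphenyl)-3-{4-methoxy-3-[4-(methoxycarbonyl)phenoxy]phenyl}propanoic acid F1. Coupling with N-hydroxyphthalimide (N,N'-diisopropylcarbodiimide, DMAP cat., CH2Cl2) gives its 1,3-dioxoisoindolin-2-yl ester F2. Radical reductive decarboxylation (Hantzsch ester, Ru(bpy)3Cl2 1 mol %, DMF, blue LEDs, rt) gives methyl 4-{5-[2-(3-acetoxyphenyl)ethyl]-2-methoxyphenoxy}benzoate F3. Methanolysis (K2CO3, MeOH) then comes back to the route at 9.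

Risk at step 7 (SNAr on a fluoride that carries an ortho alkoxy donor, at high temperature next to a methyl ester). The fallback sets out from 9 and replaces SNAr by copper-catalysed Ullmann etherification. Commercial 4-bromo-3-hydroxybenzaldehyde is benzylated (BnBr, K2CO3, DMF) to 3-(benzyloxy)-4-bromobenzaldehyde F4. F4 is coupled with 9 (CuI 10 mol %, N,N-dimethylglycine hydrochloride 30 mol %, Cs2CO3, dioxane, 100 °C), which comes back to the route at 12.

Risk at step 11 (macrocyclic Wittig; oligomerisation competes with ring closure). The fallback sets out from 12 and closes the ring by reductive carbonyl coupling instead. LiAlH4 (THF, 0 °C) reduces ester and aldehyde to {4-[5-(2-{3-[2-(benzyloxy)-4-(hydroxymethyl)phenoxy]phenyl}ethyl)-2-methoxyphenoxy]phenyl}methanol F5. MnO2 (CH2Cl2, rt) oxidises both benzylic alcohols to 4-[5-(2-{3-[2-(benzyloxy)-4-formylphenoxy]phenyl}ethyl)-2-methoxyphenoxy]benzaldehyde F6. Intramolecular McMurry coupling (TiCl4, Zn, pyridine, THF, reflux, slow addition under high dilution) comes back to the route at 19.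

**Further compounds**
F1 | step 3 | racemic 2-(3-acetoxyphenyl)-3-{4-methoxy-3-[4-(methoxycarbonyl)phenoxy]phenyl}propanoic acid | COC(=O)c1ccc(Oc2cc(CC(C(=O)O)c3cccc(OC(C)=O)c3)ccc2OC)cc1
F2 | step 3 | 1,3-dioxoisoindolin-2-yl ester of F1 (racemic) | COC(=O)c1ccc(Oc2cc(CC(C(=O)ON3C(=O)c4ccccc4C3=O)c3cccc(OC(C)=O)c3)ccc2OC)cc1
F3 | step 3 | methyl 4-{5-[2-(3-acetoxyphenyl)ethyl]-2-methoxyphenoxy}benzoate | COC(=O)c1ccc(Oc2cc(CCc3cccc(OC(C)=O)c3)ccc2OC)cc1
F4 | step 7 | 3-(benzyloxy)-4-bromobenzaldehyde | O=Cc1ccc(Br)c(OCc2ccccc2)c1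
F5 | step 11 | {4-[5-(2-{3-[2-(benzyloxy)-4-(hydroxymethyl)phenoxy]phenyl}ethyl)-2-methoxyphenoxy]phenyl}methanol | OCc1ccc(Oc2cc(CCc3cccc(Oc4ccc(CO)cc4OCc4ccccc4)c3)ccc2OC)cc1
F6 | step 11 | 4-[5-(2-{3-[2-(benzyloxy)-4-formylphenoxy]phenyl}ethyl)-2-methoxyphenoxy]benzaldehyde | O=Cc1ccc(Oc2cc(CCc3cccc(Oc4ccc(C=O)cc4OCc4ccccc4)c3)ccc2OC)cc1
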